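**Retrosynthetic overview**
The target is reached from a fully protected acid by two unmasking steps: allyl off ring B, then three silyl ethers off.
Key disconnection: in ring A the carboxyl carbon C1 lies between the methoxy carbon C2 and the aryloxy carbon C6. Because C6 and C1 are neighbours, the C6–O(aryl) and C1–CO2H bonds are cut together, giving a 3-methoxy-type aryne (C6≡C1), the ring B phenoxide and CO2.
The aryne precursor (ring A ortho-silylaryl triflate) comes from 4-hydroxy-2-methoxybenzaldehyde: O-carbamate, Brown methallylboration (sets the only stereocentre, S), hydration, silylation, carbamate-directed silylation of C1, carbamate to triflate.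
The ring B phenol comes from 2-hydroxy-3-methoxy-5-methylbenzaldehyde: demethylation, selective 3-O-allylation, reduction, silylation of the primary alcohol.
No ring is formed: rings A and B are bought as benzene rings; ring A is elaborated first (steps 1–8), ring B second (steps 9–12), and they are joined in step 13.

Key step: step 13

Assumption: 4-hydroxy-2-methoxybenzaldehyde, 2-hydroxy-3-methoxy-5-methylbenzaldehyde, methallylmagnesium chloride solution and (−)-Ipc2BOMe are taken as catalogue items. The carbinol centre of the target is (S) (O > ring A carbon > CH2 > H) and keeps this descriptor in every protected intermediate.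

**Route**

Step 1
Reactants: 1 4-hydroxy-2-methoxybenzaldehyde
Product: 2 4-formyl-3-methoxyphenyl N,N-diethylcarbamate
Conditions: Et2NCOCl, K2CO3, MeCN, reflux
Reagents that add atoms: N,N-diethylcarbamoyl chloride, CCN(CC)C(=O)Cl
Why: O-carbamoylation of a phenol: the C4 phenol, acidified by the para formyl group, is the only nucleophile and is acylated under carbonate base to give the group that later directs lithiation.

Step 2
Reactants: 2 4-formyl-3-methoxyphenyl N,N-diethylcarbamate
Product: 4 (S)-4-(1-hydroxy-3-methylbut-3-en-1-yl)-3-methoxyphenyl N,N-diethylcarbamate, via borinate ester 3 (not isolated)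
Conditions: (−)-Ipc2BOMe [from (+)-α-pinene], methallylmagnesium chloride, Et2O, −78 °C → rt; then 2, −78 °C; then NaBO3·4H2O, THF/H2O, rt
Reagents that add atoms: methallylmagnesium chloride, C=C(C)C[Mg]Cl
Why: Brown asymmetric methallylboration: the B-methallyldiisopinocampheylborane formed in the flask transfers its methallyl group through a closed chair transition state to the Si face of the aldehyde, which should set the (S) carbinol centre (the sense known for (S)-1-phenylbut-3-en-1-ol from benzaldehyde), and the diethylcarbamate is inert to the borane and to the mild perborate work-up.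

Step 3
Reactants: 4 (S)-4-(1-hydroxy-3-methylbut-3-en-1-yl)-3-methoxyphenyl N,N-diethylcarbamate
Product: 5 (S)-4-[1-(tert-butyldimethylsilyloxy)-3-methylbut-3-en-1-yl]-3-methoxyphenyl N,N-diethylcarbamate
Conditions: TBSCl, imidazole, DMF, rt
Reagents that add atoms: tert-butyldimethylsilyl chloride, CC(C)(C)[Si](C)(C)Cl
Why: Silyl ether formation on the secondary benzylic alcohol is routine, removes the only O–H before the radical hydration and the later organolithium step, and does not touch the stereocentre.

Step 4
Reactants: 5 (S)-4-[1-(tert-butyldimethylsilyloxy)-3-methylbut-3-en-1-yl]-3-methoxyphenyl N,N-diethylcarbamate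
Product: 6 (S)-4-[1-(tert-butyldimethylsilyloxy)-3-hydroxy-3-methylbutyl]-3-methoxyphenyl N,N-diethylcarbamate
Conditions: Co(acac)2 (cat.), PhSiH3, O2 (1 atm), THF, rt
Reagents that add atoms: dioxygen, O=O
Why: Mukaiyama hydration: hydrogen-atom transfer from a cobalt hydride to the 1,1-disubstituted alkene gives the tertiary radical, which is trapped by O2 and reduced by the silane to the Markovnikov tertiary alcohol without affecting carbamate, silyl ether or the neighbouring stereocentre.

Step 5
Reactants: 6 (S)-4-[1-(tert-butyldimethylsilyloxy)-3-hydroxy-3-methylbutyl]-3-methoxyphenyl N,N-diethylcarbamate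
Product: 7 (S)-4-[1-(tert-butyldimethylsilyloxy)-3-methyl-3-(triethylsilyloxy)butyl]-3-methoxyphenyl N,N-diethylcarbamate
Conditions: TESOTf, 2,6-lutidine, CH2Cl2, 0 °C
Reagents that add atoms: triethylsilyl trifluoromethanesulfonate, CC[Si](CC)(CC)OS(=O)(=O)C(F)(F)F
Why: A silyl triflate with 2,6-lutidine is the standard way to silylate a hindered tertiary alcohol and leaves the molecule free of acidic protons.

Step 6
Reactants: 7 (S)-4-[1-(tert-butyldimethylsilyloxy)-3-methyl-3-(triethylsilyloxy)butyl]-3-methoxyphenyl N,N-diethylcarbamate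
Product: 9 (S)-4-[1-(tert-butyldimethylsilyloxy)-3-methyl-3-(triethylsilyloxy)butyl]-3-methoxy-2-(trimethylsilyl)phenyl N,N-diethylcarbamate, via aryllithium 8 (not isolated)
Conditions: s-BuLi, TMEDA, THF, −78 °C; then TMSCl, −78 °C → rt
Reagents that add atoms: chlorotrimethylsilane, C[Si](C)(C)Cl
Why: Directed ortho-metalation: ring A C1 lies between the carbamate oxygen on C6 and the methoxy group on C2, the cooperatively activated site at which 1,3-dioxygenated arenes are lithiated, and at −78 °C the aryllithium should be silylated before anionic ortho-Fries migration or benzylic deprotonation can compete.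

Step 7
Reactants: 9 (S)-4-[1-(tert-butyldimethylsilyloxy)-3-methyl-3-(triethylsilyloxy)butyl]-3-methoxy-2-(trimethylsilyl)phenyl N,N-diethylcarbamate
Product: 10 (S)-4-[1-(tert-butyldimethylsilyloxy)-3-methyl-3-(triethylsilyloxy)butyl]-3-methoxy-2-(trimethylsilyl)phenol
Conditions: LiAlH4, THF, 0 °C → rt; aq. KNaC4H4O6 (potassium sodium tartrate) work-up
Reagents that add atoms: none
Why: Hydride reduction of the aryl carbamate: attack at the carbamate carbonyl expels the phenoxide (the amine part leaves as diethylmethylamine), alkyl silyl ethers and the aryl–silicon bond are inert to LiAlH4, and the neutral tartrate work-up avoids protodesilylation.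

Step 8
Reactants: 10 (S)-4-[1-(tert-butyldimethylsilyloxy)-3-methyl-3-(triethylsilyloxy)butyl]-3-methoxy-2-(trimethylsilyl)phenol
Product: 11 (S)-4-[1-(tert-butyldimethylsilyloxy)-3-methyl-3-(triethylsilyloxy)butyl]-3-methoxy-2-(trimethylsilyl)phenyl trifluoromethanesulfonate
Conditions: Tf2O, pyridine, CH2Cl2, 0 °C
Reagents that add atoms: trifluoromethanesulfonic anhydride, O=S(=O)(OS(=O)(=O)C(F)(F)F)C(F)(F)F
Why: O-triflation of a 2-silylphenol is the standard last operation in making ortho-silylaryl triflate aryne precursors and is compatible with alkyl silyl ethers at 0 °C.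

Step 9
Reactants: 12 2-hydroxy-3-methoxy-5-methylbenzaldehyde
Product: 13 2,3-dihydroxy-5-methylbenzaldehyde
Conditions: BBr3, CH2Cl2, −78 °C → rt; H2O
Reagents that add atoms: none
Why: Lewis-acid cleavage of the aryl methyl ether by BBr3 (bromide attack on the boron-bound methyl ether), the demethylation used for ortho-vanillin, should free the catechol without harming the aldehyde.

Step 10
Reactants: 13 2,3-dihydroxy-5-methylbenzaldehyde
Product: 15 3-(allyloxy)-2-hydroxy-5-methylbenzaldehyde, via disodium diphenoxide 14 (not isolated)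
Conditions: NaH (2.2 equiv), DMSO, rt; allyl bromide (1.0 equiv), rt; aq. HCl
Reagents that add atoms: allyl bromide, C=CCBr
Why: Williamson etherification of the dianion: the C2 phenoxide is held in conjugation and chelation with the formyl group, so the more basic and more nucleophilic C3 phenoxide should take the single equivalent of allyl bromide, the regioselectivity established for 2,3-dihydroxybenzaldehyde dianions.

Step 11
Reactants: 15 3-(allyloxy)-2-hydroxy-5-methylbenzaldehyde
Product: 16 2-(allyloxy)-6-(hydroxymethyl)-4-methylphenol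
Conditions: NaBH4, MeOH, 0 °C
Reagents that add atoms: none
Why: Borohydride reduction converts the aldehyde chemoselectively into the benzylic alcohol and leaves the allyl ether and the arene untouched.

Step 12
Reactants: 16 2-(allyloxy)-6-(hydroxymethyl)-4-methylphenol
Product: 17 2-(allyloxy)-6-{[(tert-butyldimethylsilyl)oxy]methyl}-4-methylphenol
Conditions: TBSCl (1.05 equiv), imidazole, CH2Cl2, 0 °C
Reagents that add atoms: tert-butyldimethylsilyl chloride, CC(C)(C)[Si](C)(C)Cl
Why: With one equivalent of silyl chloride the unhindered primary alcohol should be silylated in preference to the phenol, which is flanked by two ortho substituents, giving the mono-protected phenol needed as the nucleophile.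

Step 13
Reactants: 11 (S)-4-[1-(tert-butyldimethylsilyloxy)-3-methyl-3-(triethylsilyloxy)butyl]-3-methoxy-2-(trimethylsilyl)phenyl trifluoromethanesulfonate; 17 2-(allyloxy)-6-{[(tert-butyldimethylsilyl)oxy]methyl}-4-methylphenol; 18 carbon dioxide
Product: 22 6-[2-(allyloxy)-6-{[(tert-butyldimethylsilyl)oxy]methyl}-4-methylphenoxy]-3-[(S)-1-(tert-butyldimethylsilyloxy)-3-methyl-3-(triethylsilyloxy)butyl]-2-methoxybenzoic acid, via potassium phenoxide 19 (not isolated), via aryne 20 (not isolated), via arylpotassium 21 (not isolated)
Conditions: 17 (1.5 equiv), KH, THF, 0 °C; then KF, 18-crown-6, CO2 (1 atm), THF, 0 °C, slow addition of 11, → rt; then 0.5 M aq. HCl to pH 3, 0 °C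
Reagents that add atoms: none
Why: Proposed new method: fluoride attacks the trimethylsilyl group of 11 and triflate leaves, giving aryne 20 with its triple bond between ring A C6 and C1; the C2 methoxy group polarises and distorts this bond so that phenoxide 19 adds at the remote carbon C6 and the charge develops at C1, beside the inductively withdrawing oxygen, and the resulting arylpotassium 21 is captured at C1 by CO2 to give the benzoate, protonated on work-up. The closest known reaction types are the three-component coupling of arynes, amines and CO2 to anthranilic acids (KF/18-crown-6 in THF) and the fluoride-mediated O-arylation of phenols by silylaryl triflates; what is new is a phenoxide as the nucleophile in the carboxylative coupling. No ring is closed and no stereocentre is formed: the step makes the C6–O and C1–CO2H bonds between separate partners, and the remote, non-acidic (S) centre of 11 is untouched. Two selectivities are needed: attack at C6 and not at C1, secured by the methoxy group flanking the aryne (the bias that governs additions to 3-methoxybenzyne), and carboxylation and not protonation of 21, secured by the absence of any O–H or N–H (every hydroxyl silylated or allylated, the phenoxide made with KH so that only H2 is released, THF in place of acetonitrile) and by the CO2-saturated solution. O-attack by 19 is the only course because both ortho positions and the para position of ring B are substituted, reversible carbonate formation between 19 and CO2 should only store the phenoxide, and slow addition of 11 keeps the aryne away from the product carboxylate.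

Step 14
Reactants: 22 6-[2-(allyloxy)-6-{[(tert-butyldimethylsilyl)oxy]methyl}-4-methylphenoxy]-3-[(S)-1-(tert-butyldimethylsilyloxy)-3-methyl-3-(triethylsilyloxy)butyl]-2-methoxybenzoic acid
Product: 23 3-[(S)-1-(tert-butyldimethylsilyloxy)-3-methyl-3-(triethylsilyloxy)butyl]-6-[2-{[(tert-butyldimethylsilyl)oxy]methyl}-6-hydroxy-4-methylphenoxy]-2-methoxybenzoic acid
Conditions: Pd(PPh3)4 (5 mol%), morpholine, THF, rt
Reagents that add atoms: none
Why: Tsuji–Trost-type deallylation: zerovalent palladium ionises the aryl allyl ether to a π-allylpalladium phenoxide and morpholine takes up the allyl group irreversibly, conditions under which silyl ethers, the diaryl ether and the carboxylic acid are stable.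

Step 15
Reactants: 23 3-[(S)-1-(tert-butyldimethylsilyloxy)-3-methyl-3-(triethylsilyloxy)butyl]-6-[2-{[(tert-butyldimethylsilyl)oxy]methyl}-6-hydroxy-4-methylphenoxy]-2-methoxybenzoic acid
Product: 24 3-[(S)-1,3-dihydroxy-3-methylbutyl]-6-[2-hydroxy-6-(hydroxymethyl)-4-methylphenoxy]-2-methoxybenzoic acid (target)
Conditions: Bu4NF (6 equiv), THF, 0 °C → rt; then 0.5 M aq. HCl to pH 3–4, 0 °C
Reagents that add atoms: none
Why: Fluoride-mediated desilylation: Bu4NF cleaves the primary and secondary TBS ethers and the tertiary TES ether through pentacoordinate silicates under non-acidic conditions, which should spare the benzylic (S) carbinol and avoid acid-induced lactonisation onto the ring B hydroxymethyl group.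

**Compound list**
1 | 4-hydroxy-2-methoxybenzaldehyde | COc1c(C=O)ccc(O)c1 | starting material
2 | 4-formyl-3-methoxyphenyl N,N-diethylcarbamate | COc1c(C=O)ccc(OC(=O)N(CC)CC)c1 | intermediate
3 | O-diisopinocampheylboryl ether of 4 (borinate ester, not isolated) | COc1c([C@@H](OB([C@@H]2C[C@@H]3C[C@H]([C@H]2C)C3(C)C)[C@@H]2C[C@@H]3C[C@H]([C@H]2C)C3(C)C)CC(C)=C)ccc(OC(=O)N(CC)CC)c1 | intermediate
4 | (S)-4-(1-hydroxy-3-methylbut-3-en-1-yl)-3-methoxyphenyl N,N-diethylcarbamate | COc1c([C@@H](O)CC(C)=C)ccc(OC(=O)N(CC)CC)c1 | intermediate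
5 | (S)-4-[1-(tert-butyldimethylsilyloxy)-3-methylbut-3-en-1-yl]-3-methoxyphenyl N,N-diethylcarbamate | COc1c([C@@H](O[Si](C)(C)C(C)(C)C)CC(C)=C)ccc(OC(=O)N(CC)CC)c1 | intermediate
6 | (S)-4-[1-(tert-butyldimethylsilyloxy)-3-hydroxy-3-methylbutyl]-3-methoxyphenyl N,N-diethylcarbamate | COc1c([C@@H](O[Si](C)(C)C(C)(C)C)CC(C)(C)O)ccc(OC(=O)N(CC)CC)c1 | intermediate
7 | (S)-4-[1-(tert-butyldimethylsilyloxy)-3-methyl-3-(triethylsilyloxy)butyl]-3-methoxyphenyl N,N-diethylcarbamate | COc1c([C@@H](O[Si](C)(C)C(C)(C)C)CC(C)(C)O[Si](CC)(CC)CC)ccc(OC(=O)N(CC)CC)c1 | intermediate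
8 | aryllithium of 7, lithium on the ring carbon between the methoxy and carbamate oxygens (not isolated) | COc1c([C@@H](O[Si](C)(C)C(C)(C)C)CC(C)(C)O[Si](CC)(CC)CC)ccc(OC(=O)N(CC)CC)c1[Li] | intermediate
9 | (S)-4-[1-(tert-butyldimethylsilyloxy)-3-methyl-3-(triethylsilyloxy)butyl]-3-methoxy-2-(trimethylsilyl)phenyl N,N-diethylcarbamate | COc1c([C@@H](O[Si](C)(C)C(C)(C)C)CC(C)(C)O[Si](CC)(CC)CC)ccc(OC(=O)N(CC)CC)c1[Si](C)(C)C | intermediate
10 | (S)-4-[1-(tert-butyldimethylsilyloxy)-3-methyl-3-(triethylsilyloxy)butyl]-3-methoxy-2-(trimethylsilyl)phenol | COc1c([C@@H](O[Si](C)(C)C(C)(C)C)CC(C)(C)O[Si](CC)(CC)CC)ccc(O)c1[Si](C)(C)C | intermediate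
11 | (S)-4-[1-(tert-butyldimethylsilyloxy)-3-methyl-3-(triethylsilyloxy)butyl]-3-methoxy-2-(trimethylsilyl)phenyl trifluoromethanesulfonate | COc1c([C@@H](O[Si](C)(C)C(C)(C)C)CC(C)(C)O[Si](CC)(CC)CC)ccc(OS(=O)(=O)C(F)(F)F)c1[Si](C)(C)C | intermediate
12 | 2-hydroxy-3-methoxy-5-methylbenzaldehyde | COc1cc(C)cc(C=O)c1O | starting material
13 | 2,3-dihydroxy-5-methylbenzaldehyde | Oc1cc(C)cc(C=O)c1O | intermediate
14 | disodium 3-formyl-5-methylbenzene-1,2-diolate (not isolated) | [Na+].[Na+].[O-]c1cc(C)cc(C=O)c1[O-] | intermediate
15 | 3-(allyloxy)-2-hydroxy-5-methylbenzaldehyde | C=CCOc1cc(C)cc(C=O)c1O | intermediate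
16 | 2-(allyloxy)-6-(hydroxymethyl)-4-methylphenol | C=CCOc1cc(C)cc(CO)c1O | intermediate
17 | 2-(allyloxy)-6-{[(tert-butyldimethylsilyl)oxy]methyl}-4-methylphenol | Oc1c(OCC=C)cc(C)cc1CO[Si](C)(C)C(C)(C)C | intermediate
18 | carbon dioxide | O=C=O | starting material
19 | potassium 2-(allyloxy)-6-{[(tert-butyldimethylsilyl)oxy]methyl}-4-methylphenoxide (not isolated) | [K+].[O-]c1c(OCC=C)cc(C)cc1CO[Si](C)(C)C(C)(C)C | intermediate
20 | ring A aryne, triple bond between C6 and C1, methoxy on C2, (S) side chain on C3 (not isolated) | COC1=C([C@@H](O[Si](C)(C)C(C)(C)C)CC(C)(C)O[Si](CC)(CC)CC)C=CC#C1 | intermediate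
21 | C1 arylpotassium formed by addition of 19 to C6 of 20 (not isolated) | COc1c([C@@H](O[Si](C)(C)C(C)(C)C)CC(C)(C)O[Si](CC)(CC)CC)ccc(Oc2c(OCC=C)cc(C)cc2CO[Si](C)(C)C(C)(C)C)c1[K] | intermediate
22 | 6-[2-(allyloxy)-6-{[(tert-butyldimethylsilyl)oxy]methyl}-4-methylphenoxy]-3-[(S)-1-(tert-butyldimethylsilyloxy)-3-methyl-3-(triethylsilyloxy)butyl]-2-methoxybenzoic acid | COc1c([C@@H](O[Si](C)(C)C(C)(C)C)CC(C)(C)O[Si](CC)(CC)CC)ccc(Oc2c(OCC=C)cc(C)cc2CO[Si](C)(C)C(C)(C)C)c1C(=O)O | intermediate
23 | 3-[(S)-1-(tert-butyldimethylsilyloxy)-3-methyl-3-(triethylsilyloxy)butyl]-6-[2-{[(tert-butyldimethylsilyl)oxy]methyl}-6-hydroxy-4-methylphenoxy]-2-methoxybenzoic acid | COc1c([C@@H](O[Si](C)(C)C(C)(C)C)CC(C)(C)O[Si](CC)(CC)CC)ccc(Oc2c(O)cc(C)cc2CO[Si](C)(C)C(C)(C)C)c1C(=O)O | intermediate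
24 | 3-[(S)-1,3-dihydroxy-3-methylbutyl]-6-[2-hydroxy-6-(hydroxymethyl)-4-methylphenoxy]-2-methoxybenzoic acid (CNP0452050.2) | COc1c([C@@H](O)CC(C)(C)O)ccc(Oc2c(O)cc(C)cc2CO)c1C(=O)O | target

**Step count**
Total: 15 steps.
Longest linear sequence: 11 steps (steps 1–8, 13, 14, 15); the ring B branch is steps 9–12.

**Steps most likely to fail**

1. Step 13 (three-component coupling). The C1 aryl anion may be protonated before it meets CO2, the phenoxide may be held back as its carbonate so that the aryne is consumed by other nucleophiles (fluoride, the product carboxylate), or part of the addition may occur at C1.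
Fallback (known chemistry), from 11 and 17, back at 22: the two bond formations are separated. 11 and 17 are first joined in the established two-component way (CsF, MeCN, rt, no CO2; fluoride-induced O-arylation of a phenol by a silylaryl triflate, the C1 anion being protonated by the medium) to give the C1-unsubstituted diaryl ether F1. F1 is then lithiated at C1, between the C2 methoxy and C6 aryloxy oxygens (n-BuLi, TMEDA, THF, −40 → 0 °C; the ortho-lithiation of 1,3-dioxygenated arenes between the two oxygens), and the aryllithium is quenched with CO2 and acidified mildly to give 22. Deprotonation next to the allyl ether oxygen is the competing process there, which is why this order is the reserve and not the plan.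

2. Step 6 (directed lithiation on the full side chain). Lithiation may go to the wrong site (the benzylic C–H beside the silyloxy group followed by silyl migration from oxygen to carbon, or C5), or the carbamoyl group may migrate to C1 by an anionic ortho-Fries shift.
Fallback, from 2, back at 9: the lithiation is moved to the start, before any benzylic ether or stereocentre exists. Aldehyde 2 is converted into 4-(dimethoxymethyl)-3-methoxyphenyl N,N-diethylcarbamate F2 (HC(OMe)3, cat. TsOH, MeOH). F2 is lithiated between the two oxygens and silylated (s-BuLi, TMEDA, THF, −78 °C; TMSCl) to give the silylated acetal F3. Mild hydrolysis (pyridinium tosylate, acetone/H2O) gives 4-formyl-3-methoxy-2-(trimethylsilyl)phenyl N,N-diethylcarbamate F4. The operations of steps 2–5 are then run on F4: methallylboration to the (S)-homoallylic alcohol F5, silylation to the TBS ether F6, hydration to the tertiary alcohol F7, and triethylsilylation, which gives 9.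

3. Step 2 (asymmetric methallylboration). Facial selectivity may be eroded, for example by coordination of the ortho methoxy group or of magnesium salts to boron, giving material of insufficient enantiomeric purity that cannot be corrected later.
Fallback, from 2, back at 4: carbon–carbon bond formation and stereocontrol are separated. Methallylmagnesium chloride adds to 2 (THF, −78 °C) to give the racemic homoallylic alcohol F8. Dess–Martin periodinane (NaHCO3-buffered, CH2Cl2, 0 °C) gives the β,γ-unsaturated aryl ketone F9. Corey–Bakshi–Shibata reduction with (R)-2-methyl-CBS-oxazaborolidine and catecholborane (toluene, −78 °C), with the aryl group as the large substituent, should then deliver hydride to the face that gives (S)-alcohol 4.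

**Further compounds**
F1 | step 13 | tert-butyl{(S)-1-[4-(2-(allyloxy)-6-{[(tert-butyldimethylsilyl)oxy]methyl}-4-methylphenoxy)-2-methoxyphenyl]-3-methyl-3-(triethylsilyloxy)butoxy}dimethylsilane (22 with H in place of the carboxyl group at ring A C1) | COc1c([C@@H](O[Si](C)(C)C(C)(C)C)CC(C)(C)O[Si](CC)(CC)CC)ccc(Oc2c(OCC=C)cc(C)cc2CO[Si](C)(C)C(C)(C)C)c1
F2 | step 6 | 4-(dimethoxymethyl)-3-methoxyphenyl N,N-diethylcarbamate | COc1c(C(OC)OC)ccc(OC(=O)N(CC)CC)c1
F3 | step 6 | 4-(dimethoxymethyl)-3-methoxy-2-(trimethylsilyl)phenyl N,N-diethylcarbamate | COc1c(C(OC)OC)ccc(OC(=O)N(CC)CC)c1[Si](C)(C)C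
F4 | step 6 | 4-formyl-3-methoxy-2-(trimethylsilyl)phenyl N,N-diethylcarbamate | COc1c(C=O)ccc(OC(=O)N(CC)CC)c1[Si](C)(C)C
F5 | step 6 | (S)-4-(1-hydroxy-3-methylbut-3-en-1-yl)-3-methoxy-2-(trimethylsilyl)phenyl N,N-diethylcarbamate | COc1c([C@@H](O)CC(C)=C)ccc(OC(=O)N(CC)CC)c1[Si](C)(C)C
F6 | step 6 | (S)-4-[1-(tert-butyldimethylsilyloxy)-3-methylbut-3-en-1-yl]-3-methoxy-2-(trimethylsilyl)phenyl N,N-diethylcarbamate | COc1c([C@@H](O[Si](C)(C)C(C)(C)C)CC(C)=C)ccc(OC(=O)N(CC)CC)c1[Si](C)(C)C
F7 | step 6 | (S)-4-[1-(tert-butyldimethylsilyloxy)-3-hydroxy-3-methylbutyl]-3-methoxy-2-(trimethylsilyl)phenyl N,N-diethylcarbamate | COc1c([C@@H](O[Si](C)(C)C(C)(C)C)CC(C)(C)O)ccc(OC(=O)N(CC)CC)c1[Si](C)(C)C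
F8 | step 2 | racemic 4-(1-hydroxy-3-methylbut-3-en-1-yl)-3-methoxyphenyl N,N-diethylcarbamate | COc1c(C(O)CC(C)=C)ccc(OC(=O)N(CC)CC)c1
F9 | step 2 | 3-methoxy-4-(3-methylbut-3-enoyl)phenyl N,N-diethylcarbamate | COc1c(C(=O)CC(C)=C)ccc(OC(=O)N(CC)CC)c1
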